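Numbering: quinolizidine N5; ring A = C1–C4 (C2 ketone, C3 methyl); ring B = C6–C9; fusion carbon C9a; the target is C2-symmetric, (1R,3S,9S,9aR) in each half.
Retrosynthesis: cut N5–C4 (aza-Michael) and C9a–C1 (Mannich) in both halves, which opens both rings A and the 16-membered ring to two copies of one piperidine; then cut ring B at C6–C7, C8–C9 and N5–C9a.
Enabling feature: in ring B, C9a is an N-bearing CH (a latent aldehyde carbon), C9 is its α-carbon, C6 is an aminomethyl carbon and C7–C8 are two bare methylenes, so ring B is the sum of an enolizable aldehyde, CH2=N and an ethylene 1,2-dipole (1,1-bis(phenylsulfonyl)ethene, sulfones removed later).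
Forward: ring B is made in one pot (enamine Michael, Mannich, hemiaminal); two monomers are joined head to tail by two N-acyliminium Mannich reactions that close the 16-membered ring; ester to isopropenyl ketone, Boc removal and double aza-Michael closure then give both rings A.
Stereochemistry: C9 from the (R)-diarylprolinol silyl ether catalyst; C9a from axial attack on an iminium ion locked by the gem-bis-sulfone (anti to C9–H); C1 and C3 by equilibration α to the ketone.

Key step: step 1

Assumption: 1, 2, 3 and the (R)-catalyst are purchased; the (S) descriptor at C9 is assigned from the steric-shielding model for diarylprolinol silyl ether enamines, and C1 is carried as an epimer mixture until step 8.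

Step 1
Reactants: 1 methyl 9-oxononanoate; 2 1,1-bis(phenylsulfonyl)ethene; 3 tert-butyl N-[(4-methylphenyl)sulfonylmethyl]carbamate
Product: 6 tert-butyl (3S)-2-hydroxy-3-(7-methoxy-7-oxoheptyl)-5,5-bis(phenylsulfonyl)piperidine-1-carboxylate (mixture at C-2), via Michael adduct aldehyde 4 (not isolated), via acyclic carbamate aldehyde 5 (not isolated)
Conditions: (R)-2-{bis[3,5-bis(trifluoromethyl)phenyl](trimethylsilyloxy)methyl}pyrrolidine (10 mol %), CH2Cl2, −40 °C; then 3, Cs2CO3, −20 to 0 °C (one pot)
Reagents that add atoms: none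
Why: Proposed new method: the aldehyde and the amine catalyst form an E-enamine whose C9 adds to the CH2 terminus of 2 (C8–C9 bond); hydrolysis returns the catalyst and leaves a bis-sulfonyl C–H acid (pKa about 12) whose cesium salt adds to tert-butyl N-methylidenecarbamate released from 3 by loss of sulfinate (C6–C7 bond), and the carbamate N–H then adds to the aldehyde (N5–C9a bond). The closest known reaction type is the one-pot organocatalytic Michael / aza-Henry / hemiaminalization synthesis of piperidines from aldehydes, nitroalkenes and N-acyl or N-sulfonyl imines; the enamine Michael addition of aldehydes to 2 and the Mannich addition of substituted bis(phenylsulfonyl)methyl anions to imines made from α-amido sulfones are each known separately, and what is new is the bis-sulfone as the two-carbon acceptor–donor unit of the cascade. Ring B closes by 6-exo-trig addition of nitrogen to the C9a carbonyl after two intermolecular C–C bond formations. C9 is set by the catalyst, whose diarylsilyloxymethyl group shields one face of the anti enamine, so the (R)-catalyst should give the (S) center; C9a forms as a mixture that does not matter because it is ionized in step 4. The step needs the Mannich reaction to occur at C7 and not at the aldehyde α-carbon and needs C9 to stay unepimerized: the five pKa units between the bis-sulfone C–H and the aldehyde α-C–H, the reluctance of the α-branched aldehyde to re-form an enamine, the low temperature and the fast hemiaminal closure (after which C9 is no longer α to a carbonyl) should secure both.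

Step 2
Reactants: 6 tert-butyl (3S)-2-hydroxy-3-(7-methoxy-7-oxoheptyl)-5,5-bis(phenylsulfonyl)piperidine-1-carboxylate
Product: 7 tert-butyl (3S)-2-methoxy-3-(7-methoxy-7-oxoheptyl)-5,5-bis(phenylsulfonyl)piperidine-1-carboxylate (mixture at C-2)
Conditions: MeOH, pyridinium p-toluenesulfonate (cat.), 3 Å sieves, rt
Reagents that add atoms: methanol, CO
Why: Acid-catalyzed hemiaminal to N,O-acetal exchange through the N-acyliminium ion, which methanol traps faster than the ion can lose the C9 proton, gives a base-stable N-acyliminium precursor without setting any controlled stereocenter.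

Step 3
Reactants: 7 tert-butyl (3S)-2-methoxy-3-(7-methoxy-7-oxoheptyl)-5,5-bis(phenylsulfonyl)piperidine-1-carboxylate
Product: 8 tert-butyl (3S)-3-[7-(tert-butyldimethylsilyloxy)-7-methoxyhept-6-en-1-yl]-2-methoxy-5,5-bis(phenylsulfonyl)piperidine-1-carboxylate (ketene silyl acetal)
Conditions: lithium diisopropylamide (LDA), THF, −78 °C; TBSCl, DMPU, −78 to 0 °C; non-aqueous work-up
Reagents that add atoms: tert-butyldimethylsilyl chloride (TBSCl), CC(C)(C)[Si](C)(C)Cl
Why: Kinetic ester enolization and O-silylation (silyl ketene acetal formation) take place at the only acidic C–H, the CH2 α to the ester (future C1), because C7 is quaternary and the N,O-acetal and carbamate are inert at −78 °C; the enol ether geometry is immaterial.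

Step 4
Reactants: 8 ketene silyl acetal N,O-acetal monomer (two molecules)
Product: 10 macrocyclic bis(N-Boc-5,5-bis(phenylsulfonyl)piperidine) dimethyl diester (16-membered ring; 2R,3S in each piperidine), via linear head-to-tail dimer 9 (not isolated)
Conditions: tert-butyldimethylsilyl triflate (TBSOTf, 0.3 equiv), CH2Cl2, −78 to −40 °C, slow addition of 8 (final 5 mM)
Reagents that add atoms: none
Why: This is a silyl-triflate-catalyzed N-acyliminium Mukaiyama–Mannich reaction run twice: ionization at C9a and attack by the ketene acetal carbon C1 can only pair head with tail, so the first event gives 9 and the second closes the 16-membered ring, while the C7 gem-bis-sulfone keeps the C9 side chain equatorial in the half-chair iminium ion so that axial attack anti to the C9–H bond should set C9a cis to C9 (9aR with 9S); C1 forms as a mixture corrected in step 8.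

Step 5
Reactants: 10 macrocyclic bis(N-Boc-5,5-bis(phenylsulfonyl)piperidine) dimethyl diester
Product: 11 macrocyclic bis(N-Boc-piperidine) dimethyl diester (2R,3S in each piperidine)
Conditions: Mg turnings (excess), MeOH, rt to 50 °C
Reagents that add atoms: none
Why: Single-electron reductive desulfonylation with magnesium in methanol cleaves all four C–S bonds (the α-sulfonyl carbanions are protonated by the solvent), a known way to remove this helper from β-carbamoylamino bis-sulfones, and leaves methyl esters, carbamates and the C9 and C9a centers untouched.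

Step 6
Reactants: 11 macrocyclic bis(N-Boc-piperidine) dimethyl diester
Product: 12 macrocyclic bis(N-Boc-piperidine) bis(N-methoxy-N-methylamide)
Conditions: MeNH(OMe)·HCl, isopropylmagnesium chloride (i-PrMgCl), THF, −20 to 0 °C
Reagents that add atoms: N,O-dimethylhydroxylamine hydrochloride, CNOC.Cl
Why: Aminolysis of the methyl esters by the chloromagnesium amide of N,O-dimethylhydroxylamine (Weinreb amide formation) needs no free ester enolate, so the β-carbamate is not eliminated, and no stereocenter is set.

Step 7
Reactants: 12 macrocyclic bis(N-Boc-piperidine) bis(N-methoxy-N-methylamide)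
Product: 13 macrocyclic bis(N-Boc-piperidine) bis(isopropenyl ketone)
Conditions: isopropenylmagnesium bromide (CH2=C(CH3)MgBr), THF, 0 °C; aq. NH4Cl
Reagents that add atoms: isopropenylmagnesium bromide, C=C(C)[Mg]Br
Why: In this Weinreb ketone synthesis the alkenyl Grignard reagent adds only once because the chelated tetrahedral magnesium intermediate survives until work-up, giving the enones that carry C2, C3, C4 and the methyl group of each ring A.

Step 8
Reactants: 13 macrocyclic bis(N-Boc-piperidine) bis(isopropenyl ketone)
Product: 15 target CNP0268544.6 (1R,3S,9S,9aR in each quinolizidin-2-one half), via bis-amino bis-enone 14 (not isolated)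
Conditions: TFA, CH2Cl2, 0 °C; evaporate; K2CO3, MeOH, rt to 40 °C (5 mM)
Reagents that add atoms: none
Why: Acidolysis of both Boc groups and neutralization release secondary amines that close each ring A by 6-endo-trig intramolecular aza-Michael addition of N5 to C4 of the adjacent isopropenyl ketone, and carbonate-mediated enolization should then equilibrate C1 and C3 to the equatorial (1R,3S) arrangement of the trans-fused quinolizidinone, C9 and C9a not being enolizable.

Compound list
1 | methyl 9-oxononanoate | COC(=O)CCCCCCCC=O | starting material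
2 | 1,1-bis(phenylsulfonyl)ethene | C=C(S(=O)(=O)c1ccccc1)S(=O)(=O)c1ccccc1 | starting material
3 | tert-butyl N-[(4-methylphenyl)sulfonylmethyl]carbamate | Cc1ccc(cc1)S(=O)(=O)CNC(=O)OC(C)(C)C | starting material
4 | methyl (8S)-8-formyl-10,10-bis(phenylsulfonyl)decanoate (formed in the flask) | COC(=O)CCCCCC[C@H](C=O)CC(S(=O)(=O)c1ccccc1)S(=O)(=O)c1ccccc1 | intermediate
5 | methyl (8S)-11-[(tert-butoxycarbonyl)amino]-8-formyl-10,10-bis(phenylsulfonyl)undecanoate (formed in the flask) | COC(=O)CCCCCC[C@H](C=O)CC(CNC(=O)OC(C)(C)C)(S(=O)(=O)c1ccccc1)S(=O)(=O)c1ccccc1 | intermediate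
6 | tert-butyl (3S)-2-hydroxy-3-(7-methoxy-7-oxoheptyl)-5,5-bis(phenylsulfonyl)piperidine-1-carboxylate (C-2 epimers) | COC(=O)CCCCCC[C@H]1CC(S(=O)(=O)c2ccccc2)(S(=O)(=O)c2ccccc2)CN(C(=O)OC(C)(C)C)C1O | intermediate
7 | tert-butyl (3S)-2-methoxy-3-(7-methoxy-7-oxoheptyl)-5,5-bis(phenylsulfonyl)piperidine-1-carboxylate (C-2 epimers) | COC(=O)CCCCCC[C@H]1CC(S(=O)(=O)c2ccccc2)(S(=O)(=O)c2ccccc2)CN(C(=O)OC(C)(C)C)C1OC | intermediate
8 | tert-butyl (3S)-3-[7-(tert-butyldimethylsilyloxy)-7-methoxyhept-6-en-1-yl]-2-methoxy-5,5-bis(phenylsulfonyl)piperidine-1-carboxylate | COC(O[Si](C)(C)C(C)(C)C)=CCCCCC[C@H]1CC(S(=O)(=O)c2ccccc2)(S(=O)(=O)c2ccccc2)CN(C(=O)OC(C)(C)C)C1OC | intermediate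
9 | linear head-to-tail dimer (formed in the flask): C-2 of one (2R,3S)-N-Boc-5,5-bis(phenylsulfonyl)piperidine, whose C-3 chain still ends in the ketene silyl acetal, is bonded to the ester α-carbon of a second unit that keeps its 2-methoxy group | COC(O[Si](C)(C)C(C)(C)C)=CCCCCC[C@H]1CC(S(=O)(=O)c2ccccc2)(S(=O)(=O)c2ccccc2)CN(C(=O)OC(C)(C)C)[C@H]1C(C(=O)OC)CCCCC[C@H]1CC(S(=O)(=O)c2ccccc2)(S(=O)(=O)c2ccccc2)CN(C(=O)OC(C)(C)C)C1OC | intermediate
10 | macrocyclic tetrasulfone: 16-membered carbocycle fused to two tert-butyl (2R,3S)-5,5-bis(phenylsulfonyl)piperidine-1-carboxylate rings; each piperidine C-2 bears a CH(CO2Me) carbon tied by a (CH2)5 chain to C-3 of the other piperidine | COC(=O)C1CCCCC[C@H]2CC(S(=O)(=O)c3ccccc3)(S(=O)(=O)c3ccccc3)CN(C(=O)OC(C)(C)C)[C@H]2C(C(=O)OC)CCCCC[C@H]2CC(S(=O)(=O)c3ccccc3)(S(=O)(=O)c3ccccc3)CN(C(=O)OC(C)(C)C)[C@@H]12 | intermediate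
11 | macrocyclic bis(N-Boc-piperidine) dimethyl diester (as 10 with CH2 in place of each C(SO2Ph)2) | COC(=O)C1CCCCC[C@H]2CCCN(C(=O)OC(C)(C)C)[C@H]2C(C(=O)OC)CCCCC[C@H]2CCCN(C(=O)OC(C)(C)C)[C@@H]12 | intermediate
12 | macrocyclic bis(N-Boc-piperidine) bis(N-methoxy-N-methylamide) (as 11 with C(=O)N(Me)OMe in place of each CO2Me) | CON(C)C(=O)C1CCCCC[C@H]2CCCN(C(=O)OC(C)(C)C)[C@H]2C(C(=O)N(C)OC)CCCCC[C@H]2CCCN(C(=O)OC(C)(C)C)[C@@H]12 | intermediate
13 | macrocyclic bis(N-Boc-piperidine) bis(isopropenyl ketone) (as 11 with C(=O)C(CH3)=CH2 in place of each CO2Me) | CC(=C)C(=O)C1CCCCC[C@H]2CCCN(C(=O)OC(C)(C)C)[C@H]2C(C(=O)C(C)=C)CCCCC[C@H]2CCCN(C(=O)OC(C)(C)C)[C@@H]12 | intermediate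
14 | macrocyclic bis(piperidine) bis(isopropenyl ketone), free amine after neutralization (formed in the flask) | CC(=C)C(=O)C1CCCCC[C@H]2CCCN[C@H]2C(C(=O)C(C)=C)CCCCC[C@H]2CCCN[C@@H]12 | intermediate
15 | CNP0268544.6: C2-symmetric bis(3-methylquinolizidin-2-one), C1 of each half tied by (CH2)5 to C9 of the other, (1R,3S,9S,9aR) in each half | C[C@H]1CN2CCC[C@@H]3CCCCC[C@H]4C(=O)[C@@H](C)CN5CCC[C@H](CCCCC[C@@H](C1=O)[C@@H]32)[C@H]45 | target

Total step count: 8. Longest linear sequence: 8 steps (from 1).

Steps most likely to fail

Step 1. The α-branched aldehyde may epimerize at C9 under the basic Mannich conditions before the ring closes, the hindered bis-sulfonyl anion may add too slowly, or the amine catalyst may consume the imine. The fallback sets out from 1 (with 2 and 3), uses only separately known reactions and returns at 7. The enamine Michael addition alone is run with the same catalyst and aldehyde 4 is isolated. It is masked (HC(OMe)3, MeOH, pyridinium p-toluenesulfonate) as methyl (8S)-8-(dimethoxymethyl)-10,10-bis(phenylsulfonyl)decanoate F1, which has no epimerizable center. The bis-sulfonyl anion of F1 is then added to the imine from 3 (Cs2CO3, CH2Cl2, forcing conditions now allowed) to give methyl (8S)-11-[(tert-butoxycarbonyl)amino]-8-(dimethoxymethyl)-10,10-bis(phenylsulfonyl)undecanoate F2. Camphor-10-sulfonic acid (cat.) in CH2Cl2 lets the carbamate nitrogen displace one methoxy group through the oxocarbenium ion, closing ring B to 7.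

Step 4. The monomer may close on itself to an 8-membered ring or grow into linear oligomers, the N-acyliminium ion may lose the C9 proton to an ene-carbamate (erasing C9), or facial selectivity may be incomplete. The fallback sets out from 7 and returns at 10 by an ordered assembly with two differently activated heads.
- Part of 7 is converted (PhSH, BF3·OEt2, CH2Cl2) into the N,S-acetal tert-butyl (3S)-3-(7-methoxy-7-oxoheptyl)-2-(phenylsulfanyl)-5,5-bis(phenylsulfonyl)piperidine-1-carboxylate F3, which silyl triflates do not ionize.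
- Enolization and silylation as in step 3 give its ketene silyl acetal F4.
- F4 and one equivalent of 7 are combined under the catalyst of step 4 at ordinary concentration; only 7 can ionize and only F4 can attack, so the product is the linear dimer with phenylsulfanyl head and methyl ester tail F5.
- LDA (1.1 equiv) and TBSCl silylate the unhindered terminal ester enolate to give the terminal ketene silyl acetal of the linear dimer F6.
- Silver triflate (AgOTf) at high dilution ionizes the N,S-acetal, and the one possible intramolecular Mannich reaction closes the ring to 10.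

Step 8. Intermolecular amine–enone addition or enone polymerization may outrun the 6-endo ring closure, or the open amino enone may be favored at equilibrium. The fallback sets out from 12 and returns at 15. EtMgBr converts 12 into the macrocyclic bis(N-Boc-piperidine) bis(ethyl ketone) F7. TFA removes the Boc groups to give the macrocyclic bis(piperidine) bis(ethyl ketone) F8. Aqueous formaldehyde in AcOH then closes each ring A by intramolecular Mannich reaction (the N-methyleneiminium ion is attacked by the C3 enol of the ethyl ketone, the only ring size possible), and K2CO3 in MeOH equilibrates C1 and C3 to give 15.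

Further compounds
F1 | step 1 | methyl (8S)-8-(dimethoxymethyl)-10,10-bis(phenylsulfonyl)decanoate | COC(=O)CCCCCC[C@H](C(OC)OC)CC(S(=O)(=O)c1ccccc1)S(=O)(=O)c1ccccc1
F2 | step 1 | methyl (8S)-11-[(tert-butoxycarbonyl)amino]-8-(dimethoxymethyl)-10,10-bis(phenylsulfonyl)undecanoate | COC(=O)CCCCCC[C@H](C(OC)OC)CC(CNC(=O)OC(C)(C)C)(S(=O)(=O)c1ccccc1)S(=O)(=O)c1ccccc1
F3 | step 4 | tert-butyl (3S)-3-(7-methoxy-7-oxoheptyl)-2-(phenylsulfanyl)-5,5-bis(phenylsulfonyl)piperidine-1-carboxylate | COC(=O)CCCCCC[C@H]1CC(S(=O)(=O)c2ccccc2)(S(=O)(=O)c2ccccc2)CN(C(=O)OC(C)(C)C)C1Sc3ccccc3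
F4 | step 4 | tert-butyl (3S)-3-[7-(tert-butyldimethylsilyloxy)-7-methoxyhept-6-en-1-yl]-2-(phenylsulfanyl)-5,5-bis(phenylsulfonyl)piperidine-1-carboxylate | COC(O[Si](C)(C)C(C)(C)C)=CCCCCC[C@H]1CC(S(=O)(=O)c2ccccc2)(S(=O)(=O)c2ccccc2)CN(C(=O)OC(C)(C)C)C1Sc3ccccc3
F5 | step 4 | linear dimer with phenylsulfanyl head and methyl ester tail (as 9 with SPh in place of the remaining 2-methoxy group and CO2Me in place of the ketene silyl acetal) | COC(=O)CCCCCC[C@H]1CC(S(=O)(=O)c2ccccc2)(S(=O)(=O)c2ccccc2)CN(C(=O)OC(C)(C)C)[C@H]1C(C(=O)OC)CCCCC[C@H]1CC(S(=O)(=O)c2ccccc2)(S(=O)(=O)c2ccccc2)CN(C(=O)OC(C)(C)C)C1Sc3ccccc3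
F6 | step 4 | terminal ketene silyl acetal of the linear dimer (as 9 with SPh in place of the remaining 2-methoxy group) | COC(O[Si](C)(C)C(C)(C)C)=CCCCCC[C@H]1CC(S(=O)(=O)c2ccccc2)(S(=O)(=O)c2ccccc2)CN(C(=O)OC(C)(C)C)[C@H]1C(C(=O)OC)CCCCC[C@H]1CC(S(=O)(=O)c2ccccc2)(S(=O)(=O)c2ccccc2)CN(C(=O)OC(C)(C)C)C1Sc3ccccc3
F7 | step 8 | macrocyclic bis(N-Boc-piperidine) bis(ethyl ketone) (as 13 with C(=O)CH2CH3 in place of each isopropenyl ketone) | CCC(=O)C1CCCCC[C@H]2CCCN(C(=O)OC(C)(C)C)[C@H]2C(C(=O)CC)CCCCC[C@H]2CCCN(C(=O)OC(C)(C)C)[C@@H]12
F8 | step 8 | macrocyclic bis(piperidine) bis(ethyl ketone) (F7 without the Boc groups) | CCC(=O)C1CCCCC[C@H]2CCCN[C@H]2C(C(=O)CC)CCCCC[C@H]2CCCN[C@@H]12
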